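**Strategy.** Numbering: ring O1, C2 (quaternary), C3, C4, C5=C6, C7; C1 is the carboxyl carbon. C2 is traced back to the ketone of an α-keto ester lying γ,δ to the C5=C6 olefin of the tetrahydrooxepine ring, a Claisen retron. A thermal [3,3] ring expansion of a 3-methylene-5-vinyl-1,4-dioxan-2-one (the cyclic enol ether of a pyruvate ester of a 2-vinyl-1,2-diol) forms C3–C4 and C5=C6 in one operation, unveils the C1–C2 keto ester and holds C4 and C7 cis, since both stay inside the eight-membered keto lactone. A Cu(OTf)2/bis(oxazoline)-catalysed Mukaiyama aldol then sets C2, and a Mitsunobu cyclodehydration closes O1–C7.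

Key step: step 8

Remark: TBS = tert-butyldimethylsilyl, TES = triethylsilyl, TMS = trimethylsilyl, TMSE = 2-(trimethylsilyl)ethyl; compounds 8 and 10–13 are racemic or stereoisomer mixtures whose stereocentres disappear in step 8.

Step 1
Reactants: 1 5-bromo-2-methylpent-2-ene
Product: 2 (2E)-5-bromo-2-methylpent-2-en-1-ol
Conditions: SeO2 (cat.), t-BuOOH, CH2Cl2, 0 °C → rt
Reagents that add atoms: tert-butyl hydroperoxide, CC(C)(C)OO (source of the oxygen atom through SeO2)
Why: Catalytic SeO2 allylic oxidation (ene reaction followed by [2,3]-sigmatropic shift) hydroxylates the methyl group trans to the chain on a gem-dimethyl trisubstituted olefin, which should give the (E)-allylic alcohol.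

Step 2
Reactants: 2 (2E)-5-bromo-2-methylpent-2-en-1-ol
Product: 3 (2E)-5-bromo-2-methyl-1-(TBSO)pent-2-ene
Conditions: TBSCl, imidazole, DMF, rt
Reagents that add atoms: tert-butyldimethylsilyl chloride, CC(C)(C)[Si](C)(C)Cl
Why: Standard silylation of the primary alcohol masks the hydroxyl for the organomagnesium steps.

Step 3
Reactants: 3 (2E)-5-bromo-2-methyl-1-(TBSO)pent-2-ene; 4 2-chloro-N-methoxy-N-methylacetamide
Product: 6 (5E)-1-chloro-6-methyl-7-(TBSO)hept-5-en-2-one, via Grignard reagent 5 (not isolated)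
Conditions: Mg, THF, rt; then 4, −20 → 0 °C; aq. NH4Cl
Reagents that add atoms: none
Why: The primary homoallylic bromide forms a Grignard reagent that acylates the N-methoxy-N-methylamide 4 through a stable chelated tetrahedral adduct (Weinreb ketone synthesis), so the addition stops at the α-chloro ketone.

Step 4
Reactants: 6 (5E)-1-chloro-6-methyl-7-(TBSO)hept-5-en-2-one
Product: 7 (5E)-6-methyl-2-oxo-7-(TBSO)hept-5-enyl acetate
Conditions: KOAc, DMF, rt
Reagents that add atoms: potassium acetate, CC(=O)[O-].[K+]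
Why: SN2 displacement of the activated α-keto chloride by acetate introduces the oxygen on C7.

Step 5
Reactants: 7 (5E)-6-methyl-2-oxo-7-(TBSO)hept-5-enyl acetate
Product: 8 rac-2-[(3E)-4-methyl-5-(TBSO)pent-3-enyl]but-3-ene-1,2-diol
Conditions: CH2=CHMgBr (3.5 equiv), THF, −78 → 0 °C; aq. NH4Cl
Reagents that add atoms: vinylmagnesium bromide, C=C[Mg]Br
Why: Excess vinyl Grignard reagent adds 1,2 to the ketone and cleaves the acetate in the same flask, giving the 2-vinyl-1,2-diol whose tertiary carbinol centre C6 is formed racemic, which is of no consequence because this centre becomes sp2 in step 8.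

Step 6
Reactants: 8 rac-2-[(3E)-4-methyl-5-(TBSO)pent-3-enyl]but-3-ene-1,2-diol; 9 pyruvic acid
Product: 11 3-hydroxy-3-methyl-5-[(3E)-4-methyl-5-(TBSO)pent-3-enyl]-5-vinyl-1,4-dioxan-2-one (cyclic hemiketal; stereoisomer mixture), via pyruvate ester 10 (not isolated)
Conditions: DCC, DMAP (cat.), CH2Cl2, −20 → 0 °C
Reagents that add atoms: none
Why: Carbodiimide (Steglich) esterification takes place at the primary hydroxyl only, after which the electrophilic pyruvate ketone is trapped by the tertiary hydroxyl as a six-membered cyclic hemiketal whose two stereocentres are both erased in steps 7 and 8.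

Step 7
Reactants: 11 3-hydroxy-3-methyl-5-[(3E)-4-methyl-5-(TBSO)pent-3-enyl]-5-vinyl-1,4-dioxan-2-one
Product: 13 rac-3-methylene-5-[(3E)-4-methyl-5-(TBSO)pent-3-enyl]-5-vinyl-1,4-dioxan-2-one, via hemiketal mesylate 12 (not isolated)
Conditions: MsCl, Et3N, CH2Cl2, −20 °C → rt
Reagents that add atoms: none
Why: Sulfonylation of the hemiketal hydroxyl and amine-induced elimination toward the methyl group, the only source of β-hydrogens, should give the exocyclic enol ether (dehydration of a hemiketal to an enol ether by E1/E2 elimination), and no stereocentre is created.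

Step 8
Reactants: 13 rac-3-methylene-5-[(3E)-4-methyl-5-(TBSO)pent-3-enyl]-5-vinyl-1,4-dioxan-2-one
Product: 14 (6Z)-7-[(3E)-4-methyl-5-(TBSO)pent-3-enyl]-5,8-dihydro-2H-oxocine-2,3(4H)-dione (eight-membered α-keto lactone)
Conditions: toluene (0.02 M), BHT (cat.), 110 °C
Reagents that add atoms: none
Why: Thermal Claisen rearrangement: the allyl vinyl ether array CH2=C(acyl)–O–C(quaternary)–CH=CH2 embedded in 13 reorganises through a six-centre transition state, forming the C3–C4 σ bond between the exocyclic methylene and the vinyl terminus and the C5=C6 π bond, while the C6–O bond breaks and the enol ether oxygen becomes the C2 ketone. The closest known reaction types are the Claisen ring expansion of 2-methylene-6-vinyl oxacycles and the Gosteli–Claisen rearrangement of 2-alkoxycarbonyl allyl vinyl ethers, both helped here by the acceptor on the vinyl ether and by full substitution at the carbinol carbon. The eight-membered ring is closed by a two-atom ring expansion of the six-membered dioxanone through a boat-like transition state in which the O–C7 tether spans the forming ring. No stereocentre is formed and the racemic C6 centre of 13 is destroyed, so both enantiomers converge on one achiral product. The selectivity needed is the olefin geometry (C4 and C7 cis), which the ring secures because this ring-expansion geometry should deliver only the cis ring olefin in an eight-membered product. Formation of the 1,2-dicarbonyl unit should make the step irreversible, and BHT is added against radical polymerisation of the alkoxyacrylate.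

Step 9
Reactants: 14 (6Z)-7-[(3E)-4-methyl-5-(TBSO)pent-3-enyl]-5,8-dihydro-2H-oxocine-2,3(4H)-dione
Product: 16 TMSE (5Z,9E)-10-methyl-2-oxo-11-(TBSO)-6-[(TESO)methyl]undeca-5,9-dienoate, via hydroxy keto ester 15 (not isolated)
Conditions: Me3SiCH2CH2OH, DMAP (cat.), CH2Cl2, rt; then Et3SiCl, imidazole, 0 °C
Reagents that add atoms: 2-(trimethylsilyl)ethanol, C[Si](C)(C)CCO; chlorotriethylsilane, CC[Si](CC)(CC)Cl
Why: The α-keto lactone is an activated ester that undergoes DMAP-catalysed transesterification with the primary alcohol, and silylation of the liberated primary allylic hydroxyl (faster than that of the tertiary hemiketal hydroxyl) drains the hemiketal equilibrium to the open-chain α-keto ester needed for two-point binding in step 12.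

Step 10
Reactants: 17 1-(2,5-dihydroxyphenyl)ethanone
Product: 18 1-[2,5-bis(TBSO)phenyl]ethanone
Conditions: TBSCl, imidazole, DMF, rt
Reagents that add atoms: tert-butyldimethylsilyl chloride, CC(C)(C)[Si](C)(C)Cl
Why: Standard silylation of both phenols gives fluoride-labile ethers that tolerate the Lewis acid of step 12.

Step 11
Reactants: 18 1-[2,5-bis(TBSO)phenyl]ethanone
Product: 19 1-[2,5-bis(TBSO)phenyl]-1-(TMSO)ethene
Conditions: TMSOTf, Et3N, CH2Cl2, 0 °C
Reagents that add atoms: trimethylsilyl trifluoromethanesulfonate, C[Si](C)(C)OS(=O)(=O)C(F)(F)F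
Why: Soft enolisation of the methyl ketone by silyl triflate and amine gives the only possible silyl enol ether without the strong base that could shift the ortho silyl group.

Step 12
Reactants: 16 TMSE (5Z,9E)-10-methyl-2-oxo-11-(TBSO)-6-[(TESO)methyl]undeca-5,9-dienoate; 19 1-[2,5-bis(TBSO)phenyl]-1-(TMSO)ethene
Product: 21 TMSE (2R,5Z,9E)-2-{2-[2,5-bis(TBSO)phenyl]-2-oxoethyl}-2-hydroxy-6-(hydroxymethyl)-10-methyl-11-(TBSO)undeca-5,9-dienoate, via bis-silylated aldol adduct 20 (not isolated)
Conditions: Cu(OTf)2 (10 mol %), (R,R)-2,2'-isopropylidenebis(4-tert-butyl-2-oxazoline) (11 mol %), THF, −78 °C; then PPTS, MeOH, 0 °C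
Reagents that add atoms: none
Why: Mukaiyama aldol addition under catalysis by a C2-symmetric bis(oxazoline) complex of divalent copper, in which the α-keto ester is bound through both carbonyl oxygen atoms in a square-planar chelate whose Si face is shielded by a tert-butyl group of the (R,R) ligand, so that the enol silane should add to the Re face of the C2 ketone and set the (R) quaternary carbinol, after which mild acidic methanolysis removes the tertiary TMS and primary TES ethers but not the TBS ethers.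

Step 13
Reactants: 21 TMSE (2R,5Z,9E)-2-{2-[2,5-bis(TBSO)phenyl]-2-oxoethyl}-2-hydroxy-6-(hydroxymethyl)-10-methyl-11-(TBSO)undeca-5,9-dienoate
Product: 22 TMSE (2R)-2-{2-[2,5-bis(TBSO)phenyl]-2-oxoethyl}-6-[(3E)-4-methyl-5-(TBSO)pent-3-enyl]-2,3,4,7-tetrahydrooxepine-2-carboxylate
Conditions: PPh3, DIAD, toluene (0.005 M), 0 °C → rt
Reagents that add atoms: none
Why: Mitsunobu cyclodehydration activates the unhindered primary allylic hydroxyl as an oxyphosphonium ion, which the ester-acidified tertiary hydroxyl displaces in an SN2 sense (7-exo-tet) helped by the cis arrangement of C4 and C7 on the olefin, and since the C2–O bond is never broken the (R) configuration is retained.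

Step 14
Reactants: 22 TMSE (2R)-2-{2-[2,5-bis(TBSO)phenyl]-2-oxoethyl}-6-[(3E)-4-methyl-5-(TBSO)pent-3-enyl]-2,3,4,7-tetrahydrooxepine-2-carboxylate
Product: 23 (2R)-2-[2-(2,5-dihydroxyphenyl)-2-oxoethyl]-6-[(3E)-5-hydroxy-4-methylpent-3-enyl]-2,3,4,7-tetrahydrooxepine-2-carboxylic acid
Conditions: TASF (tris(dimethylamino)sulfonium difluorotrimethylsilicate), DMF, 0 °C → rt; aq. NH4Cl
Reagents that add atoms: none
Why: Fluoride removes the three TBS ethers and fragments the TMSE ester with loss of ethene under nearly neutral conditions, which avoids hydroxide in the presence of the β-alkoxy aryl ketone and leaves C2 untouched.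

**Compound list**

1 | 5-bromo-2-methylpent-2-ene | CC(C)=CCCBr | starting material
2 | (2E)-5-bromo-2-methylpent-2-en-1-ol | C/C(=C\CCBr)CO | intermediate
3 | (2E)-5-bromo-2-methyl-1-(TBSO)pent-2-ene | C/C(=C\CCBr)CO[Si](C)(C)C(C)(C)C | intermediate
4 | 2-chloro-N-methoxy-N-methylacetamide | CON(C)C(=O)CCl | starting material
5 | [(3E)-4-methyl-5-(TBSO)pent-3-enyl]magnesium bromide | C/C(=C\CC[Mg]Br)CO[Si](C)(C)C(C)(C)C | intermediate
6 | (5E)-1-chloro-6-methyl-7-(TBSO)hept-5-en-2-one | C/C(=C\CCC(=O)CCl)CO[Si](C)(C)C(C)(C)C | intermediate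
7 | (5E)-6-methyl-2-oxo-7-(TBSO)hept-5-enyl acetate | C/C(=C\CCC(=O)COC(C)=O)CO[Si](C)(C)C(C)(C)C | intermediate
8 | rac-2-[(3E)-4-methyl-5-(TBSO)pent-3-enyl]but-3-ene-1,2-diol | C/C(=C\CCC(O)(CO)C=C)CO[Si](C)(C)C(C)(C)C | intermediate
9 | pyruvic acid | CC(=O)C(=O)O | starting material
10 | rac-2-hydroxy-2-[(3E)-4-methyl-5-(TBSO)pent-3-enyl]but-3-enyl 2-oxopropanoate | C/C(=C\CCC(O)(COC(=O)C(C)=O)C=C)CO[Si](C)(C)C(C)(C)C | intermediate
11 | 3-hydroxy-3-methyl-5-[(3E)-4-methyl-5-(TBSO)pent-3-enyl]-5-vinyl-1,4-dioxan-2-one (cyclic hemiketal; stereoisomer mixture) | C/C(=C\CCC1(C=C)COC(=O)C(C)(O)O1)CO[Si](C)(C)C(C)(C)C | intermediate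
12 | 3-methyl-3-(methylsulfonyloxy)-5-[(3E)-4-methyl-5-(TBSO)pent-3-enyl]-5-vinyl-1,4-dioxan-2-one | C/C(=C\CCC1(C=C)COC(=O)C(C)(OS(C)(=O)=O)O1)CO[Si](C)(C)C(C)(C)C | intermediate
13 | rac-3-methylene-5-[(3E)-4-methyl-5-(TBSO)pent-3-enyl]-5-vinyl-1,4-dioxan-2-one | C/C(=C\CCC1(C=C)COC(=O)C(=C)O1)CO[Si](C)(C)C(C)(C)C | intermediate
14 | (6Z)-7-[(3E)-4-methyl-5-(TBSO)pent-3-enyl]-5,8-dihydro-2H-oxocine-2,3(4H)-dione | C/C(=C\CC/C1=C/CCC(=O)C(=O)OC1)CO[Si](C)(C)C(C)(C)C | intermediate
15 | TMSE (5Z,9E)-6-(hydroxymethyl)-10-methyl-2-oxo-11-(TBSO)undeca-5,9-dienoate (in equilibrium with its seven-membered cyclic hemiketal) | C/C(=C\CC/C(CO)=C/CCC(=O)C(=O)OCC[Si](C)(C)C)CO[Si](C)(C)C(C)(C)C | intermediate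
16 | TMSE (5Z,9E)-10-methyl-2-oxo-11-(TBSO)-6-[(TESO)methyl]undeca-5,9-dienoate | C/C(=C\CC/C(CO[Si](CC)(CC)CC)=C/CCC(=O)C(=O)OCC[Si](C)(C)C)CO[Si](C)(C)C(C)(C)C | intermediate
17 | 1-(2,5-dihydroxyphenyl)ethanone | CC(=O)c1cc(O)ccc1O | starting material
18 | 1-[2,5-bis(TBSO)phenyl]ethanone | CC(=O)c1cc(O[Si](C)(C)C(C)(C)C)ccc1O[Si](C)(C)C(C)(C)C | intermediate
19 | 1-[2,5-bis(TBSO)phenyl]-1-(TMSO)ethene | C=C(O[Si](C)(C)C)c1cc(O[Si](C)(C)C(C)(C)C)ccc1O[Si](C)(C)C(C)(C)C | intermediate
20 | TMSE (2R,5Z,9E)-2-{2-[2,5-bis(TBSO)phenyl]-2-oxoethyl}-10-methyl-11-(TBSO)-6-[(TESO)methyl]-2-(TMSO)undeca-5,9-dienoate | C/C(=C\CC/C(CO[Si](CC)(CC)CC)=C/CC[C@@](CC(=O)c1cc(O[Si](C)(C)C(C)(C)C)ccc1O[Si](C)(C)C(C)(C)C)(C(=O)OCC[Si](C)(C)C)O[Si](C)(C)C)CO[Si](C)(C)C(C)(C)C | intermediate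
21 | TMSE (2R,5Z,9E)-2-{2-[2,5-bis(TBSO)phenyl]-2-oxoethyl}-2-hydroxy-6-(hydroxymethyl)-10-methyl-11-(TBSO)undeca-5,9-dienoate | C/C(=C\CC/C(CO)=C/CC[C@@](CC(=O)c1cc(O[Si](C)(C)C(C)(C)C)ccc1O[Si](C)(C)C(C)(C)C)(C(=O)OCC[Si](C)(C)C)O)CO[Si](C)(C)C(C)(C)C | intermediate
22 | TMSE (2R)-2-{2-[2,5-bis(TBSO)phenyl]-2-oxoethyl}-6-[(3E)-4-methyl-5-(TBSO)pent-3-enyl]-2,3,4,7-tetrahydrooxepine-2-carboxylate | C/C(=C\CCC1=CCC[C@@](CC(=O)c2cc(O[Si](C)(C)C(C)(C)C)ccc2O[Si](C)(C)C(C)(C)C)(C(=O)OCC[Si](C)(C)C)OC1)CO[Si](C)(C)C(C)(C)C | intermediate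
23 | (2R)-2-[2-(2,5-dihydroxyphenyl)-2-oxoethyl]-6-[(3E)-5-hydroxy-4-methylpent-3-enyl]-2,3,4,7-tetrahydrooxepine-2-carboxylic acid | C/C(=C\CCC1=CCC[C@@](CC(=O)c2cc(O)ccc2O)(C(=O)O)OC1)CO | target

**Step count and risks**

Total: 14 steps. Longest linear sequence: 12 steps (steps 1–9 and 12–14; steps 10 and 11 make the enol silane 19).

Steps most likely to fail:

Step 13. The tertiary hydroxyl is a weak nucleophile, so the activated allylic alcohol may be attacked at the other allylic terminus C5 (closure to a five-membered ether) or be captured by the hydrazide anion. The fallback sets out from 21: the primary allylic hydroxyl is converted chemoselectively (CBr4, PPh3, 2,6-lutidine, CH2Cl2, −30 °C) into the allylic bromide F1, and the ring is closed by silver-assisted O-alkylation of the α-hydroxy ester (Ag2O, 4 Å molecular sieves, CH2Cl2, dark), which comes back to the route at 22.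

Step 7. Activation of the hemiketal hydroxyl may lead to ionisation with ring opening and loss of the tertiary allylic oxygen instead of elimination into the methyl group. The fallback sets out from 8: the primary hydroxyl is esterified with (diethoxyphosphoryl)acetic acid (DCC, DMAP, CH2Cl2) to the phosphonoacetate F2, diazo transfer (4-acetamidobenzenesulfonyl azide, DBU, MeCN) gives the diazo ester F3, Rh2(OAc)4 (CH2Cl2, rt) brings about carbenoid insertion into the tertiary O–H bond to the phosphoryl dioxanone F4, and Horner–Wadsworth–Emmons methylenation with aqueous formaldehyde and K2CO3 comes back to the route at 13.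

Step 14. Once the phenols are free, fluoride may trigger β-elimination of the ring oxygen from the β-alkoxy ketone, followed by re-addition of the ortho-phenoxide to the enone. The fallback sets out from 22: the three silyl ethers are cleaved under buffered acidic conditions (HF·pyridine, pyridine, THF, 0 °C) to the triol ester F5, and the TMSE ester is then fragmented with acid (CF3CO2H, CH2Cl2, 0 °C), which comes back to the route at 23.

Further compounds
F1 | step 13 | allylic bromide: TMSE (2R,5Z,9E)-2-{2-[2,5-bis(TBSO)phenyl]-2-oxoethyl}-6-(bromomethyl)-2-hydroxy-10-methyl-11-(TBSO)undeca-5,9-dienoate | C/C(=C\CC/C(CBr)=C/CC[C@@](CC(=O)c1cc(O[Si](C)(C)C(C)(C)C)ccc1O[Si](C)(C)C(C)(C)C)(C(=O)OCC[Si](C)(C)C)O)CO[Si](C)(C)C(C)(C)C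
F2 | step 7 | phosphonoacetate: rac-2-hydroxy-2-[(3E)-4-methyl-5-(TBSO)pent-3-enyl]but-3-enyl 2-(diethoxyphosphoryl)acetate | C/C(=C\CCC(O)(COC(=O)CP(=O)(OCC)OCC)C=C)CO[Si](C)(C)C(C)(C)C
F3 | step 7 | diazo ester: rac-2-hydroxy-2-[(3E)-4-methyl-5-(TBSO)pent-3-enyl]but-3-enyl 2-diazo-2-(diethoxyphosphoryl)acetate | C/C(=C\CCC(O)(COC(=O)C(=[N+]=[N-])P(=O)(OCC)OCC)C=C)CO[Si](C)(C)C(C)(C)C
F4 | step 7 | phosphoryl dioxanone: diethyl {5-[(3E)-4-methyl-5-(TBSO)pent-3-enyl]-3-oxo-5-vinyl-1,4-dioxan-2-yl}phosphonate | C/C(=C\CCC1(C=C)COC(=O)C(P(=O)(OCC)OCC)O1)CO[Si](C)(C)C(C)(C)C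
F5 | step 14 | triol ester: TMSE (2R)-2-[2-(2,5-dihydroxyphenyl)-2-oxoethyl]-6-[(3E)-5-hydroxy-4-methylpent-3-enyl]-2,3,4,7-tetrahydrooxepine-2-carboxylate | C/C(=C\CCC1=CCC[C@@](CC(=O)c2cc(O)ccc2O)(C(=O)OCC[Si](C)(C)C)OC1)CO
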